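## Analysis of the target

Target 32 is a sesquineolignan of three C6C3 units. A guaiacylglycerol unit (ring A with side-chain carbons Cα, Cβ, Cγ) is joined through a Cβ–O ether to O4 of a syringyl ring (ring B), and ring B sits on C2 of a 2,3-dihydro-1-benzofuran whose benzo ring (ring C) carries the formyl group at C5 and a methoxy group at C7. The four stereocentres form two pairs: C2 and C3 of the dihydrofuran are (2R,3S), with aryl and hydroxymethyl trans, and the side chain is (αS,βR), the erythro arrangement of the Cα hydroxyl and the Cβ aryloxy group. The pairs are separated by the whole of ring B and cannot steer each other, so each has to be set by a reagent or an auxiliary. Sensitive sites are the aryl aldehyde, the free ring A phenol para to the secondary benzylic alcohol (a pair that ionises or forms a quinone methide under acid or strong base), the benzylic C2–O1 ether (acid, hydrogenolysis) and the β-aryl ether. The synthesis is hard for three reasons: ring C is a 1,2,3,5-tetrasubstituted arene with three contiguous substituents (C3a alkyl branch, C7a oxygen, C7 methoxy), the trans ring must be made in one absolute sense, and the ether oxygen of ring B is flanked by two methoxy groups, which makes an SN2 reaction of that phenoxide at the secondary Cβ unattractive. The strategy rests on the two neighbouring C–O bonds of ring C, C7a–O1 and C7–O. They lie on adjacent carbons next to the C3a branch, which is the pattern left when a tethered oxygen nucleophile adds to one carbon of a C7–C7a aryne and an electrophile is delivered to the other.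

## Retrosynthetic reasoning

**Unmasking (32 ⇐ 31 ⇐ 30 ⇐ 29).** The aldehyde is released last from the dioxolane of 31, because all earlier side-chain chemistry uses enolates, hydride and a basic ester cleavage. Before that, the two silyl ethers of 30 are removed with fluoride and the ring A allyl ether of 29 under neutral palladium catalysis. The ring A phenol is kept as an allyl ether until Cα is finished, so that no phenoxide can expel a benzylic leaving group as a quinone methide.

**Cα–O bond, with inversion (29 ⇐ 28 ⇐ 27 ⇐ 26).** An auxiliary-controlled boron aldol gives the syn adduct. With the chain drawn as a zigzag the two oxygens are on the same side, and that is the threo, (αR,βR), arrangement, not the erythro one that is needed. Cβ carries the aryl ether and cannot be inverted, so the benzylic Cα–O bond is cut and re-formed by SN2 (ester 28 from alcohol 27). Diol 26 is first silylated at the primary Cγ oxygen so that only the Cα hydroxyl reacts.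

**Cα–Cβ bond (26 ⇐ 25 ⇐ 22 + 23).** Cutting here turns the side chain into an aryloxyacetyl imide 22 and the protected vanillin 23. The ring B oxygen is already attached to the enolate carbon, so the hindered phenoxide never has to attack a secondary carbon. The forward aldol must fix Cβ as R, which the (S)-auxiliary does.

**O–CH2 bond at ring B (22 ⇐ 19 + 21; 21 ⇐ 20).** The phenol 19 is alkylated at the primary, carbonyl-activated carbon of bromoacetyl imide 21. This brings in the auxiliary and the two-carbon unit in one step.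

**Phenol adjustments (19 ⇐ 18 ⇐ 17).** The ring B oxygen is freed from a benzyl ether by hydrogenolysis. Benzyl is chosen because an acetal-type phenol protecting group could not be cleaved beside the dioxolane, and because benzyl tolerates amide bases and boron enolates. The C7 methoxy group comes from methylation of the phenol 17.

**O1–C7a and C7–O bonds (17 ⇐ 13, through 14, 15, 16).** Both ring C oxygens are removed at once. The precursor 13 is a plain ortho-fluoroarene with a benzylic alcohol two carbons away. The forward step makes the C7–C7a aryne 14, closes the dihydrofuran by addition of the alkoxide to C7a (15), and converts the resulting C7 anion into a phenol through boronate 16. Cutting here, and not at O1–C2, leaves both stereocentres untouched in the ring closure, and ring C can start from a cheap 1,2,4-trisubstituted benzene.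

**C2–C3 bond and the primary oxygen (13 ⇐ 12 ⇐ 11 ⇐ 9 + 2).** The two ring stereocentres are made together in a syn-aldol between arylacetyl imide 9 and aldehyde 2. Reductive removal of the auxiliary gives diol 12 and selective silylation gives 13. The syn adduct maps onto the trans ring because the ring closure retains configuration at both centres.

**Ring C side chain (9 ⇐ 6 + 7; 6 ⇐ 5 ⇐ 4 ⇐ 3; 2 ⇐ 1).** The aryl–CH2 bond of acid 6 is made by palladium-catalysed enolate arylation of the bromide 4, the dioxolane of aldehyde 3. Aldehyde 2 is the benzyl ether of 1.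

## Alternatives that were turned down

**Alternative 1:** The C2–C3 bond is cut. In the forward direction the aryldiazoacetate A1, whose ring C oxygen already carries the syringyl benzyl group, is decomposed by the appropriate Rh2(DOSP)4 enantiomer. The metal-bound carbene inserts into the O–CH2 C–H bond and closes the ring to the cis diester A2.
- For: the stereocentres come from a catalyst and not from an auxiliary. The C–H bond is activated by oxygen and by an electron-rich aryl group. All ring C substituents are present from the start, so no aryne and no late oxygenation are needed. In step count to the bicyclic core it is at least as short as the chosen route.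
- Against, for this target: the insertion gives the cis ring, so C3 must be epimerised α to the ester. The C3 enolate can expel the phenoxide O1 (retro-oxa-Michael ring opening), which would erase C2 as well. The carbene sits next to an ether oxygen and can form an oxonium ylide and rearrange instead of inserting. The two esters of A2 must be taken to different oxidation levels (CH2OH at C3, CHO at C5).
- Comparison: the chosen strategy gives up catalytic asymmetry. In exchange it delivers the trans ring directly from a syn-aldol adduct, with no epimerisation, and carries C5 at the aldehyde oxidation level throughout.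

**Alternative 2:** The O1–C2 bond is cut and C2 is left as a benzylic CH2 in the diarylpropyl acetate A3, whose single stereocentre (the later C3) comes from one asymmetric catalytic step. In the forward direction Ag2O oxidises the syringyl phenol of A3 to the para-quinone methide A4, and the ring C phenol adds to the exocyclic carbon to give the trans acetate A5.
- For: it is biomimetic and needs only one stereocentre from a catalyst. A5 emerges with the ring B phenol free and the aldehyde in place. In protecting-group economy it is stronger than the chosen route, which needs a benzyl ether and a dioxolane.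
- Against: C2 is planar in A4, so its configuration depends entirely on 1,2-induction from C3, which favours trans but is not guaranteed. A4 has a hydrogen on C3 and can tautomerise into conjugation with ring B, which would destroy the only stereocentre. A3, with its lone benzylic stereocentre, still needs an enantioselective synthesis of its own.
- Comparison: the chosen strategy fixes both ring stereocentres in one auxiliary-controlled aldol before ring closure and closes the ring at an sp2 aryl carbon, so neither centre ever becomes planar.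

**Alternative 3:** Both bonds from ring C to the dihydrofuran carbons, C3–C3a and O1–C2, are cut at the very end. In the forward direction 5-iodovanillin A6 and the (E)-sinapyl silyl ether A7, which already carries the protected erythro side chain, are joined with Pd(OAc)2, a chiral phosphine and Ag2CO3. Oxidative addition, carbopalladation of the alkene and C–O bond formation at the benzylic carbon give the protected target A8.
- For: it is the most convergent plan. Ring C needs no synthesis, and one step forms a C–C and a C–O bond. In step count and convergence it is clearly stronger than the chosen linear route.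
- Against: the absolute configuration at C2 and C3 would have to come from the ligand in an intermolecular oxyarylation of an electron-rich 1,2-disubstituted styrene, a reaction without dependable enantiocontrol. The side-chain stereocentres of A7 are too remote to help, so imperfect catalyst control would give diastereomers of a heavy, late intermediate that differ only at distant centres. β-Hydride elimination and loss of the allylic silyloxy group compete with C–O bond formation.
- Comparison: the chosen strategy spends more steps, but sets each stereo pair with an auxiliary on a small substrate, where diastereomers can be separated and the auxiliary recovered.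

Key step: step 9

Remark on the chemistry: (2-ethoxy-2-oxoethyl)zinc bromide, both enantiomers of 4-benzyl-1,3-oxazolidin-2-one and 4-(allyloxy)-3-methoxybenzaldehyde are taken as purchasable. In names from 22 on, "BC-aryloxy" stands for the 4-[(2R,3S)-5-(1,3-dioxolan-2-yl)-7-methoxy-3-{[(triisopropylsilyl)oxy]methyl}-2,3-dihydro-1-benzofuran-2-yl]-2,6-dimethoxyphenoxy group, i.e. 19 bound through its phenol oxygen.

## Route

Step 1
Reactants: 1 syringaldehyde (4-hydroxy-3,5-dimethoxybenzaldehyde)
Product: 2 4-(benzyloxy)-3,5-dimethoxybenzaldehyde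
Conditions: BnBr, K2CO3, DMF, 60 °C
Reagents that add atoms: benzyl bromide, BrCc1ccccc1
Why: Williamson etherification of an acidic phenol. Benzyl survives the amide base and boron enolates used later and is removed by hydrogenolysis without touching the acetal or silyl ether.

Step 2
Reactants: 3 3-bromo-4-fluorobenzaldehyde
Product: 4 2-(3-bromo-4-fluorophenyl)-1,3-dioxolane
Conditions: HOCH2CH2OH, TsOH (cat.), toluene, reflux, Dean–Stark
Reagents that add atoms: ethylene glycol, OCCO
Why: Acid-catalysed acetalisation with azeotropic removal of water. The aldehyde is masked in a base-stable form for the enolate and aryne chemistry.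

Step 3
Reactants: 4 2-(3-bromo-4-fluorophenyl)-1,3-dioxolane
Product: 5 ethyl [5-(1,3-dioxolan-2-yl)-2-fluorophenyl]acetate
Conditions: BrZnCH2CO2Et, Pd2(dba)3 (cat.), XPhos (cat.), THF, 65 °C
Reagents that add atoms: (2-ethoxy-2-oxoethyl)zinc bromide, CCOC(=O)C[Zn]Br
Why: Palladium-catalysed α-arylation of a zinc ester enolate (Reformatsky–Negishi coupling). Oxidative addition of zerovalent palladium occurs only at C–Br, and the near-neutral zinc enolate leaves acetal and aryl fluoride alone.

Step 4
Reactants: 5 ethyl [5-(1,3-dioxolan-2-yl)-2-fluorophenyl]acetate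
Product: 6 [5-(1,3-dioxolan-2-yl)-2-fluorophenyl]acetic acid
Conditions: LiOH, THF/H2O, rt; then cold 1 M HCl to pH 4
Reagents that add atoms: lithium hydroxide, [Li+].[OH-]
Why: Ester saponification. Brief cold acidification to about pH 4 should liberate the acid without hydrolysing the acetal of this unactivated benzaldehyde.

Step 5
Reactants: 6 [5-(1,3-dioxolan-2-yl)-2-fluorophenyl]acetic acid; 7 (R)-4-benzyl-1,3-oxazolidin-2-one
Product: 9 (R)-4-benzyl-3-{[5-(1,3-dioxolan-2-yl)-2-fluorophenyl]acetyl}-1,3-oxazolidin-2-one, via mixed pivalic anhydride 8 (not isolated)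
Conditions: PivCl, Et3N, THF, −20 °C; then 7, LiCl, −20 °C to rt
Reagents that add atoms: none
Why: N-Acylation of the oxazolidinone through the mixed pivalic anhydride with LiCl and Et3N. The hindered pivaloyl carbonyl directs attack to the arylacetyl carbonyl.

Step 6
Reactants: 9 (R)-4-benzyl-3-{[5-(1,3-dioxolan-2-yl)-2-fluorophenyl]acetyl}-1,3-oxazolidin-2-one; 2 4-(benzyloxy)-3,5-dimethoxybenzaldehyde
Product: 11 (4R)-4-benzyl-3-{(2R,3R)-3-[4-(benzyloxy)-3,5-dimethoxyphenyl]-2-[5-(1,3-dioxolan-2-yl)-2-fluorophenyl]-3-hydroxypropanoyl}-1,3-oxazolidin-2-one, via boron Z-enolate 10 (not isolated)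
Conditions: Bu2BOTf, iPr2NEt, CH2Cl2, −78 to 0 °C; then 2, −78 to 0 °C; pH 7 buffer, MeOH, H2O2, 0 °C
Reagents that add atoms: none
Why: Evans boron syn-aldol. The Z-enolate reacts through a closed Zimmerman–Traxler chair on the face away from the benzyl group of the (R)-auxiliary, which sets both new centres as (2R,3R), the syn relationship that becomes trans in the ring. The amine base keeps the boron triflate from opening the acetal.

Step 7
Reactants: 11 syn-aldol adduct (named in step 6)
Product: 12 (1R,2S)-1-[4-(benzyloxy)-3,5-dimethoxyphenyl]-2-[5-(1,3-dioxolan-2-yl)-2-fluorophenyl]propane-1,3-diol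
Conditions: LiBH4, THF, H2O (1 equiv), 0 °C to rt
Reagents that add atoms: none
Why: Reductive cleavage of the N-acyl oxazolidinone to the primary alcohol. The auxiliary is released for recovery, and the descriptor at C2 changes only because CH2OH ranks lower than the former carbonyl carbon.

Step 8
Reactants: 12 (1R,2S)-diol
Product: 13 (1R,2S)-1-[4-(benzyloxy)-3,5-dimethoxyphenyl]-2-[5-(1,3-dioxolan-2-yl)-2-fluorophenyl]-3-[(triisopropylsilyl)oxy]propan-1-ol
Conditions: TIPSCl, imidazole, DMF, 0 °C to rt
Reagents that add atoms: triisopropylsilyl chloride, CC(C)[Si](Cl)(C(C)C)C(C)C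
Why: Selective silylation of the primary hydroxyl over the hindered benzylic one. The bulky triisopropylsilyl group is chosen because both oxygens of this 2-aryl-1,3-diol are equally placed to reach the aryne, and silyl migration to the secondary alkoxide would exchange their roles.

Step 9
Reactants: 13 (1R,2S)-1-[4-(benzyloxy)-3,5-dimethoxyphenyl]-2-[5-(1,3-dioxolan-2-yl)-2-fluorophenyl]-3-[(triisopropylsilyl)oxy]propan-1-ol
Product: 17 (2R,3S)-2-[4-(benzyloxy)-3,5-dimethoxyphenyl]-5-(1,3-dioxolan-2-yl)-3-{[(triisopropylsilyl)oxy]methyl}-2,3-dihydro-1-benzofuran-7-ol, via lithium alkoxide aryne 14 (not isolated), via C7 aryllithium 15 (not isolated), via C7 dimethyl boronate 16 (not isolated)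
Conditions: LiTMP (3.5 equiv, from 2,2,6,6-tetramethylpiperidine and n-BuLi), THF, −78 to 0 °C; then B(OMe)3, −78 °C to rt; then H2O2, NaOH (aq), 0 °C
Reagents that add atoms: hydrogen peroxide, OO
Why: The first equivalent of LiTMP gives the lithium alkoxide, further base removes the only hydrogen ortho to fluorine, and on warming the ortho-lithio fluoride loses LiF to give aryne 14 across C7–C7a. The alkoxide oxygen adds to C7a in a 5-exo-dig closure (O1–C7a); attack at C7 would need a bridged ring, so the carbanion appears at C7, next to the new oxygen, as aryllithium 15. This is the known aryne-mediated anionic cyclisation of 2-(2-haloaryl)ethoxides to 2,3-dihydrobenzofurans with electrophilic trapping of the resulting aryllithium; here the electrophile is B(OMe)3, and boronate 16 is oxidised in the same flask by H2O2 with 1,2-migration of the aryl group from boron to oxygen (C7–O). No stereocentre is made: the C2–O and C3–C3a bonds are not touched, so the syn-aldol configuration is carried with retention into the trans ring. The selectivity needed is regiochemical and is built into the substrate: fluorine has one ortho hydrogen, so only one aryne can form, and the two-carbon tether lets oxygen reach C7a only. The hindered amine that is released is a poor proton donor toward 15, excess LiTMP holds the aryllithium until the borate is added, and the bulky silyl ether keeps the primary oxygen out of the cyclisation.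

Step 10
Reactants: 17 7-hydroxy dihydrobenzofuran (named in step 9)
Product: 18 (2R,3S)-2-[4-(benzyloxy)-3,5-dimethoxyphenyl]-5-(1,3-dioxolan-2-yl)-7-methoxy-3-{[(triisopropylsilyl)oxy]methyl}-2,3-dihydro-1-benzofuran
Conditions: MeI, K2CO3, acetone, 50 °C
Reagents that add atoms: iodomethane, CI
Why: Williamson methylation of the only free phenol; nothing else in 17 is alkylated by carbonate and iodomethane.

Step 11
Reactants: 18 7-methoxy benzyl ether (named in step 10)
Product: 19 4-[(2R,3S)-5-(1,3-dioxolan-2-yl)-7-methoxy-3-{[(triisopropylsilyl)oxy]methyl}-2,3-dihydro-1-benzofuran-2-yl]-2,6-dimethoxyphenol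
Conditions: H2 (1 atm), 10% Pd/C, EtOAc, rt
Reagents that add atoms: none
Why: Hydrogenolysis of the aryl benzyl ether under neutral conditions. Such ethers cleave much faster than the cyclic benzylic C2–O1 ether, and the acetal and silyl ether are inert without acid.

Step 12
Reactants: 20 (S)-4-benzyl-1,3-oxazolidin-2-one
Product: 21 (S)-4-benzyl-3-(bromoacetyl)-1,3-oxazolidin-2-one
Conditions: n-BuLi, THF, −78 °C; then BrCH2COBr, −78 to 0 °C
Reagents that add atoms: bromoacetyl bromide, BrCC(Br)=O
Why: N-Acylation of the lithiated oxazolidinone with an acid bromide; the acyl bromide reacts far faster than the alkyl bromide.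

Step 13
Reactants: 19 ring B phenol (named in step 11); 21 (S)-4-benzyl-3-(bromoacetyl)-1,3-oxazolidin-2-one
Product: 22 (S)-4-benzyl-3-[(BC-aryloxy)acetyl]-1,3-oxazolidin-2-one
Conditions: K2CO3, MeCN, rt
Reagents that add atoms: none
Why: Williamson-type SN2 of the phenoxide at a primary, carbonyl-activated carbon, which the hindered di-ortho-methoxy phenoxide can still reach. Attack at the imide carbonyl is unproductive because phenoxide is the better leaving group and is expelled again.

Step 14
Reactants: 22 (S)-4-benzyl-3-[(BC-aryloxy)acetyl]-1,3-oxazolidin-2-one; 23 4-(allyloxy)-3-methoxybenzaldehyde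
Product: 25 (4S)-4-benzyl-3-[(2S,3R)-3-[4-(allyloxy)-3-methoxyphenyl]-2-(BC-aryloxy)-3-hydroxypropanoyl]-1,3-oxazolidin-2-one, via boron Z-enolate 24 (not isolated)
Conditions: Bu2BOTf, iPr2NEt, CH2Cl2, −78 to 0 °C; then 23, −78 to 0 °C; pH 7 buffer, MeOH, H2O2, 0 °C
Reagents that add atoms: none
Why: Evans boron syn-aldol of an aryloxyacetyl imide. The Z-enolate and the (S)-auxiliary fix Cβ in the sense that is R in the final side chain and give Cα as the syn partner, which after step 15 is the threo (αR,βR) pair. Cα is corrected in step 17.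

Step 15
Reactants: 25 syn-aldol adduct (named in step 14)
Product: 26 (1R,2R)-1-[4-(allyloxy)-3-methoxyphenyl]-2-(BC-aryloxy)propane-1,3-diol (threo)
Conditions: LiBH4, THF, H2O (1 equiv), 0 °C
Reagents that add atoms: none
Why: Reductive removal of the auxiliary to the primary alcohol, as in step 7; the acetal, silyl ether and allyl ether are inert to borohydride.

Step 16
Reactants: 26 threo diol (named in step 15)
Product: 27 (1R,2R)-1-[4-(allyloxy)-3-methoxyphenyl]-2-(BC-aryloxy)-3-[(tert-butyldimethylsilyl)oxy]propan-1-ol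
Conditions: TBSCl, imidazole, CH2Cl2, 0 °C
Reagents that add atoms: tert-butyldimethylsilyl chloride, CC(C)(C)[Si](C)(C)Cl
Why: Selective silylation of the primary Cγ hydroxyl, so that only the benzylic Cα hydroxyl remains for the inversion.

Step 17
Reactants: 27 threo alcohol (named in step 16)
Product: 28 (1S,2R)-1-[4-(allyloxy)-3-methoxyphenyl]-2-(BC-aryloxy)-3-[(tert-butyldimethylsilyl)oxy]propyl 4-nitrobenzoate
Conditions: 4-O2NC6H4CO2H, PPh3, DIAD, THF, 0 °C to rt
Reagents that add atoms: 4-nitrobenzoic acid, OC(=O)c1ccc(cc1)[N+](=O)[O-]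
Why: Mitsunobu esterification; SN2 displacement of the oxyphosphonium group by the carboxylate inverts Cα from R to S and turns the threo pair into the erythro pair. Inversion of the benzylic carbinol is the established way from threo to erythro β-aryl ethers.

Step 18
Reactants: 28 erythro 4-nitrobenzoate (named in step 17)
Product: 29 (1S,2R)-1-[4-(allyloxy)-3-methoxyphenyl]-2-(BC-aryloxy)-3-[(tert-butyldimethylsilyl)oxy]propan-1-ol (erythro)
Conditions: K2CO3 (cat.), MeOH/THF, 0 °C to rt
Reagents that add atoms: none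
Why: Carbonate-catalysed transesterification at the acyl carbon, so Cα keeps its configuration. The ring A oxygen is still allylated, so no phenoxide can expel the benzylic ester as a quinone methide.

Step 19
Reactants: 29 erythro alcohol (named in step 18)
Product: 30 4-[(1S,2R)-2-(BC-aryloxy)-3-[(tert-butyldimethylsilyl)oxy]-1-hydroxypropyl]-2-methoxyphenol
Conditions: Pd(PPh3)4 (cat.), morpholine, THF, rt
Reagents that add atoms: none
Why: Tsuji–Trost deallylation. Zerovalent palladium ionises the aryl allyl ether and morpholine takes up the allyl group, under neutral conditions that leave the benzylic alcohol, silyl ethers and acetal alone.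

Step 20
Reactants: 30 bis-silyl ether phenol (named in step 19)
Product: 31 (1S,2R)-2-{4-[(2R,3S)-5-(1,3-dioxolan-2-yl)-3-(hydroxymethyl)-7-methoxy-2,3-dihydro-1-benzofuran-2-yl]-2,6-dimethoxyphenoxy}-1-(4-hydroxy-3-methoxyphenyl)propane-1,3-diol
Conditions: TBAF, AcOH, THF, 0 °C to rt
Reagents that add atoms: none
Why: Fluoride cleavage of both silyl ethers. Acetic acid buffers the fluoride so that the phenol para to the benzylic alcohol is not held as a phenoxide.

Step 21
Reactants: 31 dioxolane tetraol (named in step 20)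
Product: 32 (2R,3S)-2-(4-{[(1S,2R)-1,3-dihydroxy-1-(4-hydroxy-3-methoxyphenyl)propan-2-yl]oxy}-3,5-dimethoxyphenyl)-3-(hydroxymethyl)-7-methoxy-2,3-dihydro-1-benzofuran-5-carbaldehyde (target)
Conditions: AcOH/THF/H2O (3:1:1), rt
Reagents that add atoms: water, O
Why: Mild acid hydrolysis of the dioxolane. The ring oxygen para to the acetal carbon stabilises the oxocarbenium ion, so aqueous acetic acid at room temperature should suffice, and the benzylic alcohol and β-aryl ether tolerate these conditions.

## Compound list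

1 | syringaldehyde | COc1cc(C=O)cc(OC)c1O | starting material
2 | 4-(benzyloxy)-3,5-dimethoxybenzaldehyde | COc1cc(C=O)cc(OC)c1OCc1ccccc1 | intermediate
3 | 3-bromo-4-fluorobenzaldehyde | O=Cc1ccc(F)c(Br)c1 | starting material
4 | 2-(3-bromo-4-fluorophenyl)-1,3-dioxolane | Fc1ccc(cc1Br)C1OCCO1 | intermediate
5 | ethyl [5-(1,3-dioxolan-2-yl)-2-fluorophenyl]acetate | CCOC(=O)Cc1cc(ccc1F)C1OCCO1 | intermediate
6 | [5-(1,3-dioxolan-2-yl)-2-fluorophenyl]acetic acid | OC(=O)Cc1cc(ccc1F)C1OCCO1 | intermediate
7 | (R)-4-benzyl-1,3-oxazolidin-2-one | O=C1OC[C@@H](Cc2ccccc2)N1 | starting material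
8 | [5-(1,3-dioxolan-2-yl)-2-fluorophenyl]acetic pivalic anhydride | CC(C)(C)C(=O)OC(=O)Cc1cc(ccc1F)C1OCCO1 | intermediate
9 | (R)-4-benzyl-3-{[5-(1,3-dioxolan-2-yl)-2-fluorophenyl]acetyl}-1,3-oxazolidin-2-one | O=C1OC[C@@H](Cc2ccccc2)N1C(=O)Cc1cc(ccc1F)C1OCCO1 | intermediate
10 | di-n-butylboron (Z)-enolate of 9 | O=C1OC[C@@H](Cc2ccccc2)N1/C(OB(CCCC)CCCC)=C/c1cc(ccc1F)C1OCCO1 | intermediate
11 | (4R)-4-benzyl-3-{(2R,3R)-3-[4-(benzyloxy)-3,5-dimethoxyphenyl]-2-[5-(1,3-dioxolan-2-yl)-2-fluorophenyl]-3-hydroxypropanoyl}-1,3-oxazolidin-2-one | O=C1OC[C@@H](Cc2ccccc2)N1C(=O)[C@@H]([C@@H](O)c1cc(OC)c(OCc2ccccc2)c(OC)c1)c1cc(ccc1F)C1OCCO1 | intermediate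
12 | (1R,2S)-1-[4-(benzyloxy)-3,5-dimethoxyphenyl]-2-[5-(1,3-dioxolan-2-yl)-2-fluorophenyl]propane-1,3-diol | OC[C@@H]([C@@H](O)c1cc(OC)c(OCc2ccccc2)c(OC)c1)c1cc(ccc1F)C1OCCO1 | intermediate
13 | (1R,2S)-1-[4-(benzyloxy)-3,5-dimethoxyphenyl]-2-[5-(1,3-dioxolan-2-yl)-2-fluorophenyl]-3-[(triisopropylsilyl)oxy]propan-1-ol | CC(C)[Si](OC[C@@H]([C@@H](O)c1cc(OC)c(OCc2ccccc2)c(OC)c1)c1cc(ccc1F)C1OCCO1)(C(C)C)C(C)C | intermediate
14 | lithium (1R,2S)-1-[4-(benzyloxy)-3,5-dimethoxyphenyl]-2-[5-(1,3-dioxolan-2-yl)-2,3-didehydrophenyl]-3-[(triisopropylsilyl)oxy]propan-1-olate (aryne) | CC(C)[Si](OC[C@@H]([C@@H](O[Li])c1cc(OC)c(OCc2ccccc2)c(OC)c1)C1=CC(=CC#C1)C1OCCO1)(C(C)C)C(C)C | intermediate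
15 | 7-lithio-(2R,3S)-2-[4-(benzyloxy)-3,5-dimethoxyphenyl]-5-(1,3-dioxolan-2-yl)-3-{[(triisopropylsilyl)oxy]methyl}-2,3-dihydro-1-benzofuran | COc1cc(cc(OC)c1OCc1ccccc1)[C@@H]1Oc2c([Li])cc(C3OCCO3)cc2[C@H]1CO[Si](C(C)C)(C(C)C)C(C)C | intermediate
16 | dimethyl {(2R,3S)-2-[4-(benzyloxy)-3,5-dimethoxyphenyl]-5-(1,3-dioxolan-2-yl)-3-{[(triisopropylsilyl)oxy]methyl}-2,3-dihydro-1-benzofuran-7-yl}boronate | COc1cc(cc(OC)c1OCc1ccccc1)[C@@H]1Oc2c(B(OC)OC)cc(C3OCCO3)cc2[C@H]1CO[Si](C(C)C)(C(C)C)C(C)C | intermediate
17 | (2R,3S)-2-[4-(benzyloxy)-3,5-dimethoxyphenyl]-5-(1,3-dioxolan-2-yl)-3-{[(triisopropylsilyl)oxy]methyl}-2,3-dihydro-1-benzofuran-7-ol | COc1cc(cc(OC)c1OCc1ccccc1)[C@@H]1Oc2c(O)cc(C3OCCO3)cc2[C@H]1CO[Si](C(C)C)(C(C)C)C(C)C | intermediate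
18 | (2R,3S)-2-[4-(benzyloxy)-3,5-dimethoxyphenyl]-5-(1,3-dioxolan-2-yl)-7-methoxy-3-{[(triisopropylsilyl)oxy]methyl}-2,3-dihydro-1-benzofuran | COc1cc(cc(OC)c1OCc1ccccc1)[C@@H]1Oc2c(OC)cc(C3OCCO3)cc2[C@H]1CO[Si](C(C)C)(C(C)C)C(C)C | intermediate
19 | 4-[(2R,3S)-5-(1,3-dioxolan-2-yl)-7-methoxy-3-{[(triisopropylsilyl)oxy]methyl}-2,3-dihydro-1-benzofuran-2-yl]-2,6-dimethoxyphenol | COc1cc(cc(OC)c1O)[C@@H]1Oc2c(OC)cc(C3OCCO3)cc2[C@H]1CO[Si](C(C)C)(C(C)C)C(C)C | intermediate
20 | (S)-4-benzyl-1,3-oxazolidin-2-one | O=C1OC[C@H](Cc2ccccc2)N1 | starting material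
21 | (S)-4-benzyl-3-(bromoacetyl)-1,3-oxazolidin-2-one | O=C1OC[C@H](Cc2ccccc2)N1C(=O)CBr | intermediate
22 | (S)-4-benzyl-3-[(BC-aryloxy)acetyl]-1,3-oxazolidin-2-one | O=C1OC[C@H](Cc2ccccc2)N1C(=O)COc1c(OC)cc(cc1OC)[C@@H]1Oc2c(OC)cc(C3OCCO3)cc2[C@H]1CO[Si](C(C)C)(C(C)C)C(C)C | intermediate
23 | 4-(allyloxy)-3-methoxybenzaldehyde | COc1cc(C=O)ccc1OCC=C | starting material
24 | di-n-butylboron (Z)-enolate of 22 | O=C1OC[C@H](Cc2ccccc2)N1/C(OB(CCCC)CCCC)=C/Oc1c(OC)cc(cc1OC)[C@@H]1Oc2c(OC)cc(C3OCCO3)cc2[C@H]1CO[Si](C(C)C)(C(C)C)C(C)C | intermediate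
25 | (4S)-4-benzyl-3-[(2S,3R)-3-[4-(allyloxy)-3-methoxyphenyl]-2-(BC-aryloxy)-3-hydroxypropanoyl]-1,3-oxazolidin-2-one | O=C1OC[C@H](Cc2ccccc2)N1C(=O)[C@@H](Oc1c(OC)cc(cc1OC)[C@@H]1Oc2c(OC)cc(C3OCCO3)cc2[C@H]1CO[Si](C(C)C)(C(C)C)C(C)C)[C@H](O)c1ccc(OCC=C)c(OC)c1 | intermediate
26 | (1R,2R)-1-[4-(allyloxy)-3-methoxyphenyl]-2-(BC-aryloxy)propane-1,3-diol | OC[C@@H](Oc1c(OC)cc(cc1OC)[C@@H]1Oc2c(OC)cc(C3OCCO3)cc2[C@H]1CO[Si](C(C)C)(C(C)C)C(C)C)[C@H](O)c1ccc(OCC=C)c(OC)c1 | intermediate
27 | (1R,2R)-1-[4-(allyloxy)-3-methoxyphenyl]-2-(BC-aryloxy)-3-[(tert-butyldimethylsilyl)oxy]propan-1-ol | CC(C)(C)[Si](C)(C)OC[C@@H](Oc1c(OC)cc(cc1OC)[C@@H]1Oc2c(OC)cc(C3OCCO3)cc2[C@H]1CO[Si](C(C)C)(C(C)C)C(C)C)[C@H](O)c1ccc(OCC=C)c(OC)c1 | intermediate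
28 | (1S,2R)-1-[4-(allyloxy)-3-methoxyphenyl]-2-(BC-aryloxy)-3-[(tert-butyldimethylsilyl)oxy]propyl 4-nitrobenzoate | CC(C)(C)[Si](C)(C)OC[C@@H](Oc1c(OC)cc(cc1OC)[C@@H]1Oc2c(OC)cc(C3OCCO3)cc2[C@H]1CO[Si](C(C)C)(C(C)C)C(C)C)[C@@H](OC(=O)c1ccc(cc1)[N+](=O)[O-])c1ccc(OCC=C)c(OC)c1 | intermediate
29 | (1S,2R)-1-[4-(allyloxy)-3-methoxyphenyl]-2-(BC-aryloxy)-3-[(tert-butyldimethylsilyl)oxy]propan-1-ol | CC(C)(C)[Si](C)(C)OC[C@@H](Oc1c(OC)cc(cc1OC)[C@@H]1Oc2c(OC)cc(C3OCCO3)cc2[C@H]1CO[Si](C(C)C)(C(C)C)C(C)C)[C@@H](O)c1ccc(OCC=C)c(OC)c1 | intermediate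
30 | 4-[(1S,2R)-2-(BC-aryloxy)-3-[(tert-butyldimethylsilyl)oxy]-1-hydroxypropyl]-2-methoxyphenol | CC(C)(C)[Si](C)(C)OC[C@@H](Oc1c(OC)cc(cc1OC)[C@@H]1Oc2c(OC)cc(C3OCCO3)cc2[C@H]1CO[Si](C(C)C)(C(C)C)C(C)C)[C@@H](O)c1ccc(O)c(OC)c1 | intermediate
31 | (1S,2R)-2-{4-[(2R,3S)-5-(1,3-dioxolan-2-yl)-3-(hydroxymethyl)-7-methoxy-2,3-dihydro-1-benzofuran-2-yl]-2,6-dimethoxyphenoxy}-1-(4-hydroxy-3-methoxyphenyl)propane-1,3-diol | OC[C@@H](Oc1c(OC)cc(cc1OC)[C@@H]1Oc2c(OC)cc(C3OCCO3)cc2[C@H]1CO)[C@@H](O)c1ccc(O)c(OC)c1 | intermediate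
32 | (2R,3S)-2-(4-{[(1S,2R)-1,3-dihydroxy-1-(4-hydroxy-3-methoxyphenyl)propan-2-yl]oxy}-3,5-dimethoxyphenyl)-3-(hydroxymethyl)-7-methoxy-2,3-dihydro-1-benzofuran-5-carbaldehyde | COc1cc([C@H](O)[C@@H](CO)Oc2c(OC)cc([C@@H]3Oc4c(OC)cc(C=O)cc4[C@H]3CO)cc2OC)ccc1O | target

## Step count and least certain steps

Total step count: 21. Longest linear sequence: 19 steps (3 to 32 through steps 2–11 and 13–21); steps 1 and 12 are side branches.

**Step 9 (key step).** The most likely failure is protonation of the C7 aryllithium by the liberated amine before the borate is added, so that the ring closes without oxygenation. The second is migration of the silyl group from the primary to the secondary oxygen in the lithium alkoxide, after which the primary oxygen would close the ring. The third is sluggish deprotonation next to fluorine. The fallback avoids the aryne and sets out from 13. Lithiation ortho to fluorine at −78 °C with LiTMP in the presence of B(OiPr)3 borylates the aryllithium before LiF can be lost, and oxidation with H2O2 would give the fluorophenol F1. O-Methylation (MeI, K2CO3) would give the fluoroanisole F2. Mild acid hydrolysis of the dioxolane would give the fluoro aldehyde F3, in which fluorine is para to the formyl group. The benzylic alkoxide (KHMDS, THF, 0 °C) should then displace fluoride by intramolecular SNAr, 5-exo and with retention at C2, to give the dihydrobenzofuran aldehyde F4. Re-acetalisation with ethylene glycol returns to the route at 18.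

**Step 17.** The 4-alkoxyaryl group makes the benzylic oxyphosphonium ion prone to ionisation, which would give partial retention at Cα, and elimination toward the enol ether can compete. The fallback replaces substitution by oxidation and reduction and sets out from 27. Dess–Martin oxidation, buffered with NaHCO3, would give the ketone F5. Reduction with Zn(BH4)2 in Et2O at low temperature, with zinc bridging the carbonyl and the Cβ aryloxy oxygen and hydride arriving from the side of the Cβ hydrogen, should give the erythro alcohol and so rejoin the route at 29. The ketone has to be kept neutral and cold because Cβ is enolisable in it.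

**Step 14.** The boron triflate may open the dioxolane, which on ring C is para to O1 and ionises easily, or may be held by the many ether oxygens so that enolisation stays incomplete. The fallback uses no boron enolate and no inversion and sets out from 19. Mitsunobu etherification with the hydroxy ester F6 (PPh3, DIAD, inversion) would give the (R)-aryloxy ester F7, and DIBAL at −78 °C would give the aldehyde F8. Addition of the Grignard reagent F9 under non-chelating conditions should follow the polar Felkin–Anh model and give mainly the erythro alcohol, which is 29. The threo epimer would have to be separated. This path replaces steps 13 to 18.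

**Step 13.** Acyl transfer may compete with alkylation: the phenoxide or carbonate can attack the imide and release the auxiliary. The fallback builds the imide in the classical order and sets out from 19. Alkylation with ethyl bromoacetate (K2CO3) would give the ester F10, and saponification (LiOH, acidification only to pH 5) the acid F11. Activation as the mixed pivalic anhydride F12 and acylation of lithiated 20 returns to the route at 22.

## Further compounds

F1 | step 9 | (1R,2S)-1-[4-(benzyloxy)-3,5-dimethoxyphenyl]-2-[5-(1,3-dioxolan-2-yl)-2-fluoro-3-hydroxyphenyl]-3-[(triisopropylsilyl)oxy]propan-1-ol | CC(C)[Si](OC[C@@H]([C@@H](O)c1cc(OC)c(OCc2ccccc2)c(OC)c1)c1cc(cc(O)c1F)C1OCCO1)(C(C)C)C(C)C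
F2 | step 9 | (1R,2S)-1-[4-(benzyloxy)-3,5-dimethoxyphenyl]-2-[5-(1,3-dioxolan-2-yl)-2-fluoro-3-methoxyphenyl]-3-[(triisopropylsilyl)oxy]propan-1-ol | CC(C)[Si](OC[C@@H]([C@@H](O)c1cc(OC)c(OCc2ccccc2)c(OC)c1)c1cc(cc(OC)c1F)C1OCCO1)(C(C)C)C(C)C
F3 | step 9 | (1R,2S)-1-[4-(benzyloxy)-3,5-dimethoxyphenyl]-2-(2-fluoro-5-formyl-3-methoxyphenyl)-3-[(triisopropylsilyl)oxy]propan-1-ol | CC(C)[Si](OC[C@@H]([C@@H](O)c1cc(OC)c(OCc2ccccc2)c(OC)c1)c1cc(C=O)cc(OC)c1F)(C(C)C)C(C)C
F4 | step 9 | (2R,3S)-2-[4-(benzyloxy)-3,5-dimethoxyphenyl]-7-methoxy-3-{[(triisopropylsilyl)oxy]methyl}-2,3-dihydro-1-benzofuran-5-carbaldehyde | COc1cc(cc(OC)c1OCc1ccccc1)[C@@H]1Oc2c(OC)cc(C=O)cc2[C@H]1CO[Si](C(C)C)(C(C)C)C(C)C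
F5 | step 17 | (2R)-1-[4-(allyloxy)-3-methoxyphenyl]-2-(BC-aryloxy)-3-[(tert-butyldimethylsilyl)oxy]propan-1-one | CC(C)(C)[Si](C)(C)OC[C@@H](Oc1c(OC)cc(cc1OC)[C@@H]1Oc2c(OC)cc(C3OCCO3)cc2[C@H]1CO[Si](C(C)C)(C(C)C)C(C)C)C(=O)c1ccc(OCC=C)c(OC)c1
F6 | step 14 | methyl (S)-3-[(tert-butyldimethylsilyl)oxy]-2-hydroxypropanoate | COC(=O)[C@@H](O)CO[Si](C)(C)C(C)(C)C
F7 | step 14 | methyl (R)-2-(BC-aryloxy)-3-[(tert-butyldimethylsilyl)oxy]propanoate | COC(=O)[C@H](Oc1c(OC)cc(cc1OC)[C@@H]1Oc2c(OC)cc(C3OCCO3)cc2[C@H]1CO[Si](C(C)C)(C(C)C)C(C)C)CO[Si](C)(C)C(C)(C)C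
F8 | step 14 | (R)-2-(BC-aryloxy)-3-[(tert-butyldimethylsilyl)oxy]propanal | O=C[C@H](Oc1c(OC)cc(cc1OC)[C@@H]1Oc2c(OC)cc(C3OCCO3)cc2[C@H]1CO[Si](C(C)C)(C(C)C)C(C)C)CO[Si](C)(C)C(C)(C)C
F9 | step 14 | [4-(allyloxy)-3-methoxyphenyl]magnesium bromide | C=CCOc1ccc([Mg]Br)cc1OC
F10 | step 13 | ethyl (BC-aryloxy)acetate | CCOC(=O)COc1c(OC)cc(cc1OC)[C@@H]1Oc2c(OC)cc(C3OCCO3)cc2[C@H]1CO[Si](C(C)C)(C(C)C)C(C)C
F11 | step 13 | (BC-aryloxy)acetic acid | OC(=O)COc1c(OC)cc(cc1OC)[C@@H]1Oc2c(OC)cc(C3OCCO3)cc2[C@H]1CO[Si](C(C)C)(C(C)C)C(C)C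
F12 | step 13 | (BC-aryloxy)acetic pivalic anhydride | CC(C)(C)C(=O)OC(=O)COc1c(OC)cc(cc1OC)[C@@H]1Oc2c(OC)cc(C3OCCO3)cc2[C@H]1CO[Si](C(C)C)(C(C)C)C(C)C
A1 | alternative 1 | methyl 4-{[4-(benzyloxy)-3,5-dimethoxybenzyl]oxy}-3-(1-diazo-2-methoxy-2-oxoethyl)-5-methoxybenzoate | COC(=O)C(=[N+]=[N-])c1cc(cc(OC)c1OCc1cc(OC)c(OCc2ccccc2)c(OC)c1)C(=O)OC
A2 | alternative 1 | methyl cis-(2R,3S)-2-[4-(benzyloxy)-3,5-dimethoxyphenyl]-7-methoxy-5-(methoxycarbonyl)-2,3-dihydro-1-benzofuran-3-carboxylate | COc1cc(cc(OC)c1OCc1ccccc1)[C@@H]1Oc2c(OC)cc(C(=O)OC)cc2[C@@H]1C(=O)OC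
A3 | alternative 2 | (2S)-2-(5-formyl-2-hydroxy-3-methoxyphenyl)-3-(4-hydroxy-3,5-dimethoxyphenyl)propyl acetate | CC(=O)OC[C@@H](Cc1cc(OC)c(O)c(OC)c1)c1cc(C=O)cc(OC)c1O
A4 | alternative 2 | (2S)-3-(3,5-dimethoxy-4-oxocyclohexa-2,5-dien-1-ylidene)-2-(5-formyl-2-hydroxy-3-methoxyphenyl)propyl acetate | CC(=O)OC[C@@H](C=C1C=C(OC)C(=O)C(OC)=C1)c1cc(C=O)cc(OC)c1O
A5 | alternative 2 | [(2R,3S)-5-formyl-2-(4-hydroxy-3,5-dimethoxyphenyl)-7-methoxy-2,3-dihydro-1-benzofuran-3-yl]methyl acetate | COc1cc(cc(OC)c1O)[C@@H]1Oc2c(OC)cc(C=O)cc2[C@H]1COC(C)=O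
A6 | alternative 3 | 5-iodovanillin (4-hydroxy-3-iodo-5-methoxybenzaldehyde) | COc1cc(C=O)cc(I)c1O
A7 | alternative 3 | (E)-sinapyl tert-butyldimethylsilyl ether bearing at O4 the (1S,2R)-1-[4-(benzyloxy)-3-methoxyphenyl]-1,3-bis[(tert-butyldimethylsilyl)oxy]propan-2-yl group | COc1cc(ccc1OCc1ccccc1)[C@H](O[Si](C)(C)C(C)(C)C)[C@@H](CO[Si](C)(C)C(C)(C)C)Oc1c(OC)cc(cc1OC)/C=C/CO[Si](C)(C)C(C)(C)C
A8 | alternative 3 | (2R,3S)-2-(4-{[(1S,2R)-1-[4-(benzyloxy)-3-methoxyphenyl]-1,3-bis[(tert-butyldimethylsilyl)oxy]propan-2-yl]oxy}-3,5-dimethoxyphenyl)-3-{[(tert-butyldimethylsilyl)oxy]methyl}-7-methoxy-2,3-dihydro-1-benzofuran-5-carbaldehyde | COc1cc(ccc1OCc1ccccc1)[C@H](O[Si](C)(C)C(C)(C)C)[C@@H](CO[Si](C)(C)C(C)(C)C)Oc1c(OC)cc(cc1OC)[C@@H]1Oc2c(OC)cc(C=O)cc2[C@H]1CO[Si](C)(C)C(C)(C)C
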